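## Plan

1. Retrosynthesis (benzofuran numbering O1, C2, C3, C3a, C4–C7, C7a; ring A = butenolide, ring B = carbocycle): the two aryl O–CH3 bonds are cut first, then ring B is cut at C3a–C4 and C6–C7. This gives a C7–C7a–C3a half that stays on ring A (a 5-benzylidene butenolide of the pulvinone type) and a C4–C5–C6 half (an arylpyruvic ester).
2. Enabling feature: ring B is two arylpyruvate-like three-carbon units joined head to tail (benzylic carbon, oxygenated carbon, acyl-level carbon in each). C3a is the β-carbon of the ring A enoate, and O1 on C7a is an enol-lactone oxygen, so opening ring A at C2 frees a benzyl ketone enolate whose carbon is C7.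
3. Forward order: ring A first (tandem transesterification–Dieckmann), then C7 by aldol condensation, then C3a–OH to the triflate. The C4–C5–C6 ester comes from a benzyl Grignard reagent and dimethyl oxalate. One pot then does substitution at C3a, opening of ring A, closure of ring B at C6–C7 and re-closure of ring A; demethylation ends the route.
4. Stereochemistry: the target has no stereocentre; the Z-benzylidene geometry of the intermediates is erased when C7 enters ring B.

Key step: step 5

Remark on the chemistry: the two phenols are carried as methyl ethers and freed last; keto/enol pairs are drawn in one tautomer; 4-methoxybenzylmagnesium chloride is taken as the purchasable THF solution.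

## Route

Step 1
Reactants: 1 methyl 2-(4-methoxyphenyl)acetate; 2 methyl glycolate
Product: 4 4-hydroxy-3-(4-methoxyphenyl)furan-2(5H)-one, via acyloxy ester 3 (not isolated)
Conditions: KOtBu (2.5 equiv), DMF, 0 °C to rt; then 2 M HCl
Reagents that add atoms: none
Why: Tandem transesterification–Dieckmann condensation of an arylacetate with a glycolate is a known one-pot entry to 3-aryltetronic acids and is driven by formation of the stable tetronate anion.

Step 2
Reactants: 4 4-hydroxy-3-(4-methoxyphenyl)furan-2(5H)-one; 5 benzaldehyde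
Product: 7 (5Z)-5-benzylidene-4-hydroxy-3-(4-methoxyphenyl)furan-2(5H)-one, via aldol adduct 6 (not isolated)
Conditions: LiN(iPr)2 (2.2 equiv), THF, −78 °C; PhCHO, −78 °C to rt; then conc. HCl, AcOH, 60 °C
Reagents that add atoms: none
Why: The C5 carbanion of the tetronate dianion adds to the aldehyde (vinylogous aldol addition) and acid-mediated dehydration of 6 should give the conjugated ylidene butenolide, the Z isomer being favoured thermodynamically; the geometry is of no consequence because step 5 erases it.

Step 3
Reactants: 7 (5Z)-5-benzylidene-4-hydroxy-3-(4-methoxyphenyl)furan-2(5H)-one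
Product: 8 (2Z)-2-benzylidene-4-(4-methoxyphenyl)-5-oxo-2,5-dihydrofuran-3-yl trifluoromethanesulfonate
Conditions: Tf2O, Et3N, CH2Cl2, −78 to 0 °C
Reagents that add atoms: trifluoromethanesulfonic anhydride (Tf2O), O=S(=O)(OS(=O)(=O)C(F)(F)F)C(F)(F)F
Why: O-Sulfonylation of the vinylogous acid (enol triflate formation) turns C3a into a vinylogous acyl triflate carbon without touching the lactone or the ylidene.

Step 4
Reactants: 9 4-methoxybenzylmagnesium chloride; 10 dimethyl oxalate
Product: 11 methyl 3-(4-methoxyphenyl)-2-oxopropanoate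
Conditions: dimethyl oxalate (3 equiv), THF, −78 °C, slow addition of the Grignard solution; then 1 M HCl at −78 °C
Reagents that add atoms: none
Why: Acylation of a Grignard reagent by a dialkyl oxalate should stop after one addition at −78 °C with inverse addition and excess oxalate, because the tetrahedral magnesium hemiketal persists until the acidic quench, a known route to arylpyruvic esters.

Step 5
Reactants: 8 (2Z)-2-benzylidene-4-(4-methoxyphenyl)-5-oxo-2,5-dihydrofuran-3-yl trifluoromethanesulfonate; 11 methyl 3-(4-methoxyphenyl)-2-oxopropanoate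
Product: 15 5-hydroxy-3,4-bis(4-methoxyphenyl)-7-phenyl-1-benzofuran-2,6-dione, via substitution product 12 (not isolated), via ring-opened diester 13 (not isolated), via quinone methide ester 14 (not isolated)
Conditions: NaN(SiMe3)2 (2.2 equiv), 11 (2.2 equiv), THF, −78 °C; 8, −78 °C to rt; then NaOMe (5 equiv), MeOH, 50 °C; then 2 M HCl, THF, 50 °C
Reagents that add atoms: none
Why: Proposed new method: the sodium enolate of 11 should attack C3a of 8 (the β-carbon of the butenolide, a vinylogous acyl triflate) by conjugate addition–elimination to give 12 and so form C3a–C4; methoxide then opens the enol lactone at C2, which unmasks the C7a ketone as its enolate and lets benzylic C7 acylate the α-oxo ester carbon C6 (Dieckmann condensation of 13, forming C6–C7), and acidification re-closes the butenolide from the C7a enol and the C2 ester. The closest known reaction types are the addition–elimination of stabilized carbanions to β-halo or β-sulfonyloxy enoates and the methoxide-induced rearrangement of enol lactones into carbocycles, in which the enolate set free by lactone opening is C-acylated by an ester (as in ylidene phthalide to indane-1,3-dione and pyrandione to hydroxyquinone conversions). Ring B closes by a 6-exo-trig acylation and ring A re-forms by a 5-exo-trig lactonization; no stereocentre is created and the Z geometry of 8 is erased. The step needs carbon attack of the ambident enolate at C3a, which the soft carbon terminus and the irreversible loss of triflate from the C3a adduct alone should secure. It also needs acylation of C7 at C6 and not at C2 (five-membered closure to a cyclopentene-1,3-dione): after deprotonation at C4 the C2 ester is the acceptor end of a push–pull dienolate and so deactivated, while C6 remains an α-oxo ester carbon. Self-aldol of 11 is held back by using it only as its preformed enolate.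

Step 6
Reactants: 15 5-hydroxy-3,4-bis(4-methoxyphenyl)-7-phenyl-1-benzofuran-2,6-dione
Product: 16 peniophorin (5-hydroxy-3,4-bis(4-hydroxyphenyl)-7-phenyl-1-benzofuran-2,6-dione)
Conditions: BBr3 (8 equiv), CH2Cl2, −78 °C to rt; then H2O
Reagents that add atoms: none
Why: Lewis-acid ether cleavage by BBr3 should remove both aryl methyl groups, while the lactone and the chelating hydroxy quinone methide are only complexed and are returned on aqueous work-up.

## Compound list

1 | methyl 2-(4-methoxyphenyl)acetate | COC(=O)Cc1ccc(OC)cc1 | starting material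
2 | methyl glycolate (methyl 2-hydroxyacetate) | COC(=O)CO | starting material
3 | methyl 2-{[2-(4-methoxyphenyl)acetyl]oxy}acetate | COC(=O)COC(=O)Cc1ccc(OC)cc1 | intermediate (not isolated)
4 | 4-hydroxy-3-(4-methoxyphenyl)furan-2(5H)-one | O=C1OCC(O)=C1c1ccc(OC)cc1 | intermediate
5 | benzaldehyde | O=Cc1ccccc1 | starting material
6 | 4-hydroxy-5-[hydroxy(phenyl)methyl]-3-(4-methoxyphenyl)furan-2(5H)-one (racemic, both diastereomers) | O=C1OC(C(O)c2ccccc2)C(O)=C1c1ccc(OC)cc1 | intermediate (not isolated)
7 | (5Z)-5-benzylidene-4-hydroxy-3-(4-methoxyphenyl)furan-2(5H)-one | O=C1O/C(=C\c2ccccc2)C(O)=C1c1ccc(OC)cc1 | intermediate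
8 | (2Z)-2-benzylidene-4-(4-methoxyphenyl)-5-oxo-2,5-dihydrofuran-3-yl trifluoromethanesulfonate | O=C1O/C(=C\c2ccccc2)C(OS(=O)(=O)C(F)(F)F)=C1c1ccc(OC)cc1 | intermediate
9 | 4-methoxybenzylmagnesium chloride | COc1ccc(C[Mg]Cl)cc1 | starting material
10 | dimethyl oxalate | COC(=O)C(=O)OC | starting material
11 | methyl 3-(4-methoxyphenyl)-2-oxopropanoate | COC(=O)C(=O)Cc1ccc(OC)cc1 | intermediate
12 | methyl 3-[(2Z)-2-benzylidene-4-(4-methoxyphenyl)-5-oxo-2,5-dihydrofuran-3-yl]-3-(4-methoxyphenyl)-2-oxopropanoate (racemic, largely enolized) | COC(=O)C(=O)C(c1ccc(OC)cc1)C1=C(c2ccc(OC)cc2)C(=O)O/C1=C\c1ccccc1 | intermediate (not isolated)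
13 | dimethyl (2Z)-2,4-bis(4-methoxyphenyl)-5-oxo-3-(phenylacetyl)hex-2-enedioate (racemic; alkene geometry as delivered by lactone opening, labile in the dienolate) | COC(=O)/C(c1ccc(OC)cc1)=C(\C(=O)Cc1ccccc1)C(c1ccc(OC)cc1)C(=O)C(=O)OC | intermediate (not isolated)
14 | methyl 2-[2,5-dihydroxy-6-(4-methoxyphenyl)-4-oxo-3-phenylcyclohexa-2,5-dien-1-ylidene]-2-(4-methoxyphenyl)acetate (exocyclic alkene geometry labile by tautomerism) | COC(=O)C(c1ccc(OC)cc1)=C1C(O)=C(c2ccccc2)C(=O)C(O)=C1c1ccc(OC)cc1 | intermediate (not isolated)
15 | 5-hydroxy-3,4-bis(4-methoxyphenyl)-7-phenyl-1-benzofuran-2,6-dione | O=C1OC2=C(c3ccccc3)C(=O)C(O)=C(c3ccc(OC)cc3)C2=C1c1ccc(OC)cc1 | intermediate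
16 | peniophorin, 5-hydroxy-3,4-bis(4-hydroxyphenyl)-7-phenyl-1-benzofuran-2,6-dione | O=C1OC2=C(c3ccccc3)C(=O)C(O)=C(c3ccc(O)cc3)C2=C1c1ccc(O)cc1 | target

## Count and risks

Total steps: 6. Longest linear sequence: 5 (steps 1, 2, 3, 5, 6); step 4 is a one-step branch.

Steps most likely to fail:

**Step 5.** The ambident enolate may attack through oxygen, or the sulfonyl group may be transferred to it, instead of carbon–carbon bond formation at C3a. After lactone opening the Claisen closure may take the five-membered course onto C2, and re-lactonization may stay incomplete. The fallback uses known chemistry, takes ring B ready-made and closes ring A last; it sets out from 1 and comes back at 15.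
- Ester 1 is saponified (LiOH, aqueous THF) to 4-methoxyphenylacetic acid F1.
- Tetrabromo-1,4-benzoquinone and NaOMe in MeOH should give 2,5-dibromo-3,6-dimethoxy-1,4-benzoquinone F2.
- Two successive Suzuki–Miyaura couplings (Pd(PPh3)4, Na2CO3, aqueous dioxane) follow: first with one equivalent of phenylboronic acid to 2-bromo-3,6-dimethoxy-5-phenyl-1,4-benzoquinone F3, then with 4-methoxyphenylboronic acid to 2,5-dimethoxy-3-(4-methoxyphenyl)-6-phenyl-1,4-benzoquinone F4.
- Hydrolysis of the two vinylogous esters (aqueous NaOH, MeOH, then HCl) should give 2,5-dihydroxy-3-(4-methoxyphenyl)-6-phenyl-1,4-benzoquinone F5.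
- Perkin-type condensation of F5 with F1 (Ac2O, NaOAc, 120 °C; O-acylation, then intramolecular Knoevenagel condensation) should give 3,4-bis(4-methoxyphenyl)-2,6-dioxo-7-phenyl-2,6-dihydro-1-benzofuran-5-yl acetate F6. The regioisomer with the aryl groups at C4 and C7 exchanged is expected as well and must be separated.
- Dilute HCl in aqueous THF cleaves the enol acetate of F6 to 15.

**Step 2.** Dianion formation may be incomplete, and the aldol adduct may revert during the acidic dehydration. The fallback masks the acidic hydroxyl so that a mono-anion aldol and a separate elimination are used; it sets out from 4 and comes back at 7.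
- 4 is O-methylated (Me2SO4, K2CO3, acetone) to 4-methoxy-3-(4-methoxyphenyl)furan-2(5H)-one F7.
- C5 lithiation (LiN(iPr)2, THF, −78 °C) and addition to benzaldehyde 5 should give 5-[hydroxy(phenyl)methyl]-4-methoxy-3-(4-methoxyphenyl)furan-2(5H)-one F8.
- Acid-catalysed dehydration (TsOH, toluene, reflux) should give (Z)-5-benzylidene-4-methoxy-3-(4-methoxyphenyl)furan-2(5H)-one F9.
- LiBr in DMF at 100 °C cleaves only the vinylogous methyl ester and returns 7.

**Step 6.** The quinone methide chromophore may be degraded, or the lactone opened, under the strongly Lewis-acidic conditions, and the second ether may be cleaved incompletely. The fallback takes the chromophore out of play by reduction before deprotection; it sets out from 15 and comes back at 16.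
- Na2S2O4 in aqueous THF should reduce 15 to the leuco compound 5,6-dihydroxy-3,4-bis(4-methoxyphenyl)-7-phenyl-1-benzofuran-2(3H)-one F10 (racemic at C3).
- Demethylation of this plain aryl ether (48% HBr, AcOH, reflux) should give 5,6-dihydroxy-3,4-bis(4-hydroxyphenyl)-7-phenyl-1-benzofuran-2(3H)-one F11.
- Oxidation of the catechol (air in aqueous NaHCO3, or Ag2O in acetone) to the ortho-quinone, which tautomerizes through its acidic C3–H to the quinone methide, should give 16.

## Further compounds

F1 | step 5 | 4-methoxyphenylacetic acid | COc1ccc(CC(=O)O)cc1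
F2 | step 5 | 2,5-dibromo-3,6-dimethoxy-1,4-benzoquinone | COC1=C(Br)C(=O)C(OC)=C(Br)C1=O
F3 | step 5 | 2-bromo-3,6-dimethoxy-5-phenyl-1,4-benzoquinone | COC1=C(Br)C(=O)C(OC)=C(c2ccccc2)C1=O
F4 | step 5 | 2,5-dimethoxy-3-(4-methoxyphenyl)-6-phenyl-1,4-benzoquinone | COC1=C(c2ccc(OC)cc2)C(=O)C(OC)=C(c2ccccc2)C1=O
F5 | step 5 | 2,5-dihydroxy-3-(4-methoxyphenyl)-6-phenyl-1,4-benzoquinone | COc1ccc(cc1)C1=C(O)C(=O)C(c2ccccc2)=C(O)C1=O
F6 | step 5 | 3,4-bis(4-methoxyphenyl)-2,6-dioxo-7-phenyl-2,6-dihydro-1-benzofuran-5-yl acetate | CC(=O)OC1=C(c2ccc(OC)cc2)C2=C(c3ccc(OC)cc3)C(=O)OC2=C(c2ccccc2)C1=O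
F7 | step 2 | 4-methoxy-3-(4-methoxyphenyl)furan-2(5H)-one | COC1=C(c2ccc(OC)cc2)C(=O)OC1
F8 | step 2 | 5-[hydroxy(phenyl)methyl]-4-methoxy-3-(4-methoxyphenyl)furan-2(5H)-one (racemic, both diastereomers) | COC1=C(c2ccc(OC)cc2)C(=O)OC1C(O)c1ccccc1
F9 | step 2 | (Z)-5-benzylidene-4-methoxy-3-(4-methoxyphenyl)furan-2(5H)-one | COC1=C(c2ccc(OC)cc2)C(=O)O/C1=C\c1ccccc1
F10 | step 6 | 5,6-dihydroxy-3,4-bis(4-methoxyphenyl)-7-phenyl-1-benzofuran-2(3H)-one (racemic) | O=C1Oc2c(-c3ccccc3)c(O)c(O)c(-c3ccc(OC)cc3)c2C1c1ccc(OC)cc1
F11 | step 6 | 5,6-dihydroxy-3,4-bis(4-hydroxyphenyl)-7-phenyl-1-benzofuran-2(3H)-one (racemic) | O=C1Oc2c(-c3ccccc3)c(O)c(O)c(-c3ccc(O)cc3)c2C1c1ccc(O)cc1
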